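(The readings were computed with made-up constants, and the scatter is random.)

Compare the runs at equal E: the flask, charged with 0.16 M of Q, shares its 0.480 M of E with the west and south runs and differs from them in the charge of Q.

| flask | Q | E | remark | time |
|---|---|---|---|---|
| west | 0.080 M | 0.48 M | run made earlier |  |
| south | 0.12 M | 0.48 M | run made earlier |  |
| south-west | 0.16 M | 0.24 M | run made earlier |  |
| flask | 0.16 M | 0.480 M |  | 50 min |

| run | time / min | Z / % | X / % |
|---|---|---|---|
| west | 5.00 | 7.6 | 12.1 |
| west | 8.00 | 7.9 | 3.6 |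
| west | 12.0 | 8.0 | 0.5 |
| west | 20.0 | 8.5 | 0.1 |
| west | 40.0 | 8.7 | 0 |
| west | 60.0 | 8.3 | 0 |
| south | 5.00 | 11.3 | 10.7 |
| south | 8.00 | 10.5 | 3.5 |
| south | 12.0 | 11.4 | 0.7 |
| south | 20.0 | 11.0 | 0 |
| south | 40.0 | 11.0 | 0.2 |
| south | 60.0 | 11.0 | 0.2 |
| south-west | 5.00 | 25.3 | 4.8 |
| south-west | 10.0 | 26.2 | 0.7 |
| south-west | 15.0 | 25.8 | 0 |
| south-west | 30.0 | 26.0 | 0 |
| south-west | 60.0 | 25.3 | 0.2 |

(standard deviation of a reading: 0.3 percentage points)

- equivalents of E to Q, everything else as given, that leave most Z at 50 min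
- the amount of Z then, in percent of the Q charged
- the amount of Z with the amounts as given

The readings look contradictory: the west run, with 6.00 equivalents of E, ends at 8.3 % of Z, less than the 25.3 % of the south-west run with 1.50 equivalents, so more reagent stands beside less product. X clears this up: at 5.00 min the west run holds 12.1 % of X, more than the 4.8 % of the south-west run, so Z is a middle stage that E carries on to X. From the last west and south readings:

m = ln(Z south / Z west) / ln(Q south / Q west) = 0.695

This m, the apparent order in Q of the final percentage of Z at fixed E, carries the south reading to the flask: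

Z = Z south × (Q flask / Q south)^m = 13.4 %

The forecast says 14.2 % for the flask, above this reckoning, and 26.5 % at 1.3 equiv, on the ground: “Z then stops changing, while X simply decays to J.”

The flask gives 13.8 %, and its best is 26.2 % at 1.25 equiv.

    E → L (k = 0.0307 s⁻¹)
    E + Z → X (k = 0.393 L mol⁻¹ s⁻¹)
    Q ⇌ D (K = 2.10, k = 0.242 s⁻¹)
    X → J (k = 0.00694 s⁻¹)
    Q + E → Z (k = 0.630 L mol⁻¹ s⁻¹)

Carried to a neighbour flask with 0.096 M of Q and the same E, m gives 9.42 % against the 9.17 % that this neighbour gives. In the flask, Q + E → Z, E + Z → X and E → L ran while E lasted, and by 5.00 min E stood at 0 %, with Z at 13.8 %, X at 9.66 % and L at 0.238 M. X → J then went on beside a steady Z, X reaching 0 % by 25.0 min, and at 50.0 min the flask held J at 68.6 % and Z at 13.8 %.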